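(The numbers are those of an exercise; the rest is arithmetic.)

Late in this flask, at the time asked, I expected the chains to be a record of its early hours, so I reckoned those.

free monomer 0.31 M (fed, over 15 h); transfer agent 9.30 mM; initiator 0.2 mol%; time 20 h

1. average number of monomer units in a chain (chains begun, living or dead) at 20 h
2. part of the free monomer that has reacted at 20 h

    living end + transfer agent → dead chain (k1 = 1.6 /M/min)
    living end + free monomer → dead end (k2 = 0.0010 /M/min)
    free monomer + living end → monomer in chains + living end, rate k3*[living end]*[free monomer] (k3 = 12 /M/min)
    free monomer + initiator → living end + monomer in chains (k4 = 0.16 /M/min)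
    free monomer → uncatalysed product (k5 = 9.5 × 10⁻⁴ /min)

Free monomer was fed at F = 0.0207 M/h, so at first it rose as F times the elapsed time. A living end dies on transfer agent with a pseudo-first-order lifetime τ = 1.12 h, one over the transfer constant times the charge. Initiator falls on the rising monomer, and its clock is tN = 2.25 h, the moment when its loss rate times the elapsed time reaches one. Both are shorter than the feed time. I took a typical chain to start at tN and die τ later, seeing free monomer near F(tN+τ). With g the growth constant, that makes gτF(tN+τ) = 56.1 units, the chain yield. I took the chains begun as the initiator charge, 0.620 mM, so they hold 11.2 % of the monomer. The rest, fed on average 12.5 h before the reading, decays by the uncatalysed step, which gives c = 56.5 %.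

The forecast gave 56 (45 to 68) and 54.5 % (50 % to 59 %), saying that later “the uncatalysed loss takes over”. The simulation gave 54.2 and 54.1 %.

The bit-by-bit addition shortened this flask's chains: without it the average was 186, not 54.2. This flask's chain yield was 56.1. In a neighbour flask charged with 0.023 M of transfer agent, τ is 0.453 h and the chain yield 18.2; the simulation of that neighbour gave 20.4, with 4.09 % of the charged free monomer in chains.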